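**Strategy.** Ring B of the naphthazarin (C4a, C5, C6, C7, C8, C8a) carries hydroxyls on C5 and C8, which makes it a latent second quinone fused at C4a–C8a. It is disconnected at C4a–C5 and C8–C8a. One Diels–Alder reaction joins 1,4-bis(tert-butyldimethylsilyloxy)cyclohexa-1,3-diene to the unsubstituted C=C of an (S)-2-alkyl-1,4-benzoquinone. That quinone already holds the tiglate, the prenyl unit and the only stereocentre. The reaction forms both bonds, closes ring B and fixes oxygen on both bridgeheads, where elimination is impossible. Oxidation, ethylene extrusion and desilylation finish the target. tert-Butyldimethylsilyl is preferred to trimethylsilyl so that the bridgehead ethers outlast enolisation and chromatography.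

Key step: step 6

Remark on configuration: the carbinol centre of the target is (S) (O > ring C2 > CH2 > H), which is the alkannin series, and the enoate is (E).
Remark on numbering: the naphthalene numbering of the target (quinone C1–C4, side chain on C2) is used for all bridged compounds.
Assumption: the two naphthazarin tautomers interconvert fast, so the drawn tautomer stands for both.

Step 1
Reactants: 1 2,5-dimethoxybenzaldehyde
Product: 3 (S)-1-(2,5-dimethoxyphenyl)but-3-en-1-ol, via borinate ester 2 (not isolated)
Conditions: Ipc2B(allyl) [(+)-α-pinene series, 1.2 equiv], Et2O, −78 °C; then NaOH, H2O2, 0 to 23 °C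
Reagents that add atoms: B-allyldiisopinocampheylborane, C=CCB([C@@H]1C[C@@H]2C[C@H]([C@H]1C)C2(C)C)[C@@H]1C[C@@H]2C[C@H]([C@H]1C)C2(C)C
Why: Brown allylboration runs through a closed chair Zimmerman–Traxler transition state in which the isopinocampheyl groups derived from (+)-α-pinene expose the Si face of the aryl aldehyde to the allyl group, which should set the (S)-carbinol centre with high enantioselectivity, and alkaline H2O2 then frees the alcohol from borinate 2.

Step 2
Reactants: 3 (S)-1-(2,5-dimethoxyphenyl)but-3-en-1-ol; 4 2-methylbut-2-ene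
Product: 5 (S)-1-(2,5-dimethoxyphenyl)-4-methylpent-3-en-1-ol
Conditions: 4 (large excess, co-solvent), second-generation Grubbs catalyst (H2IMes)(PCy3)Cl2Ru=CHPh (3 mol%), CH2Cl2, 23 to 35 °C, sealed tube
Reagents that add atoms: none
Why: Olefin cross-metathesis of a terminal alkene with a large excess of 2-methylbut-2-ene is the standard way to turn an allyl into a prenyl group, the free alcohol is tolerated, the trisubstituted product re-enters the cycle only slowly, and the carbinol centre is not touched.

Step 3
Reactants: 5 (S)-1-(2,5-dimethoxyphenyl)-4-methylpent-3-en-1-ol; 6 tiglic acid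
Product: 7 (S)-1-(2,5-dimethoxyphenyl)-4-methylpent-3-enyl (E)-2-methylbut-2-enoate
Conditions: DCC (1.5 equiv), DMAP (0.3 equiv), CH2Cl2, 0 to 23 °C
Reagents that add atoms: none
Why: Steglich esterification acylates the oxygen without breaking the C–O bond of the carbinol, so the (S) configuration is retained, and tiglic acid is the thermodynamically preferred (E) isomer, so DMAP cannot degrade its geometry.

Step 4
Reactants: 7 (S)-1-(2,5-dimethoxyphenyl)-4-methylpent-3-enyl (E)-2-methylbut-2-enoate
Product: 8 (S)-1-(3,6-dioxocyclohexa-1,4-dien-1-yl)-4-methylpent-3-enyl (E)-2-methylbut-2-enoate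
Conditions: (NH4)2Ce(NO3)6 (2.3 equiv), MeCN/H2O, 0 °C, short contact time
Reagents that add atoms: water, O
Why: Oxidative demethylation of a 1,4-dimethoxyarene by tetravalent cerium (two one-electron oxidations, with capture of water and loss of methanol at both ether carbons) is fast at 0 °C on the electron-rich ring, whereas the trisubstituted alkene, the enoate and the carbinol C–H are oxidised far more slowly.

Step 5
Reactants: 9 cyclohexane-1,4-dione
Product: 10 1,4-bis(tert-butyldimethylsilyloxy)cyclohexa-1,3-diene
Conditions: TBSOTf (2.2 equiv), Et3N (3 equiv), CH2Cl2, 0 to 23 °C; bulb-to-bulb distillation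
Reagents that add atoms: tert-butyldimethylsilyl triflate, CC(C)(C)[Si](C)(C)OS(=O)(=O)C(F)(F)F
Why: In this double soft enolisation with silyl triflate and amine, the ketone that remains after the first silyl enol ether has formed loses its doubly activated allylic α-hydrogen, which gives the conjugated 1,3-diene, and any unconjugated 1,4-diene isomer cannot enter a [4+2] reaction and is removed by distillation or carried as ballast.

Step 6
Reactants: 8 (S)-1-(3,6-dioxocyclohexa-1,4-dien-1-yl)-4-methylpent-3-enyl (E)-2-methylbut-2-enoate; 10 1,4-bis(tert-butyldimethylsilyloxy)cyclohexa-1,3-diene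
Product: 11 endo adduct, 5,8-bis(tert-butyldimethylsilyloxy)-5,8-ethano-4a,5,8,8a-tetrahydronaphthalene-1,4-dione carrying the (S)-tigloyloxy-4-methylpent-3-enyl chain on C2. H-4a and H-8a are cis and lie on the side of the ethano bridge, and the enedione ring lies under C6=C7. One facial isomer is drawn and the other is expected beside it.
Conditions: 10 (1.5 equiv), PhMe, 23 to 45 °C, Ar, dark
Reagents that add atoms: none
Why: The s-cis-locked, electron-rich bis(silyl enol ether) 10 (high HOMO) and quinone 8 (low LUMO) combine in a concerted, suprafacial, normal-electron-demand [4+2] cycloaddition that forms C4a–C5 and C8–C8a in one event. The closest known reaction type is the Diels–Alder addition of benzo- and naphthoquinones to 1-alkoxy- or 1-silyloxycyclohexa-1,3-dienes, the first half of the Alder–Rickert arene synthesis. Ring B (C4a–C5–C6–C7–C8–C8a) is closed by intermolecular cycloaddition, and the CH2–CH2 unit of the diene becomes the ethano bridge of a bicyclo[2.2.2]octene. C4a and C8a emerge cis because addition to the ring alkene is suprafacial, C5 and C8 are locked to them by the bicycle, secondary orbital overlap places the enedione under the new C6=C7 bond (endo), and the remote (S)-carbinol centre exerts little facial control, so two facial isomers are expected, both of which converge in step 8. The only selectivity required is between the two quinone C=C bonds, and the branched C2 substituent secures it by shielding C2=C3 and making it less electrophilic, while the symmetry of the diene removes any question of orientation. Lewis acids are left out because they would divert the silyl enol ether into Mukaiyama–Michael addition, and light is excluded because endo adducts of this kind undergo intramolecular [2+2] cage formation.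

Step 7
Reactants: 11 endo adduct
Product: 13 bridged quinone, 5,8-bis(tert-butyldimethylsilyloxy)-5,8-ethano-5,8-dihydronaphthalene-1,4-dione with the (S) side chain on C2 (bridgehead configuration as in the drawn isomer of 11, accompanied by the other bridgehead diastereomer), via bridged hydroquinone 12 (not isolated)
Conditions: Et3N (0.2 equiv), Ag2O (2.5 equiv), Na2SO4, CH2Cl2, 0 to 23 °C, dark
Reagents that add atoms: none
Why: Amine-catalysed double enolisation aromatises the enedione (erasing C4a and C8a), and Ag2O present from the start oxidises hydroquinone 12 as it forms, which keeps low the concentration of the one intermediate that could expel tiglate through an ortho-quinone methide, while the bridgehead ethers cannot β-eliminate (Bredt's rule) and their silyl groups block retro-aldol opening.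

Step 8
Reactants: 13 bridged quinone
Product: 14 (S)-1-[5,8-bis(tert-butyldimethylsilyloxy)-1,4-dioxo-1,4-dihydronaphthalen-2-yl]-4-methylpent-3-enyl (E)-2-methylbut-2-enoate
Conditions: PhCl (0.02 M, degassed), BHT (5 mol%), 110 to 130 °C, Ar sweep, dark
Reagents that add atoms: none
Why: In this Alder–Rickert cycloreversion the bicyclo[2.2.2]octa-2,5-diene can fragment in only one way, by retro-Diels–Alder loss of its saturated two-carbon bridge as ethylene, a process driven by aromatisation of ring B and gas evolution and eased by the donor bridgehead oxygens facing the acceptor quinone, and it erases C5 and C8 so that both diastereomers of 13 converge on 14.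

Step 9
Reactants: 14 bis(silyl) naphthoquinone
Product: 15 target, (S)-1-(5,8-dihydroxy-1,4-dioxo-1,4-dihydronaphthalen-2-yl)-4-methylpent-3-enyl (E)-2-methylbut-2-enoate
Conditions: Bu4NF and AcOH (2.4 equiv each), THF, 0 °C; work-up at pH 4 to 5
Reagents that add atoms: none
Why: Fluoride-induced cleavage of aryl silyl ethers is fast here because each phenoxide, stabilised by its peri carbonyl, is a good leaving group, and the acetic acid buffer keeps the medium close to neutral so that the tiglate, the carbinol centre and the base-sensitive naphthazarin survive.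

**Compound list**

1 | 2,5-dimethoxybenzaldehyde | COc1ccc(OC)c(C=O)c1 | starting material
2 | (S)-1-(2,5-dimethoxyphenyl)but-3-enyl diisopinocampheylborinate | C=CC[C@H](OB([C@@H]1C[C@@H]2C[C@H]([C@H]1C)C2(C)C)[C@@H]1C[C@@H]2C[C@H]([C@H]1C)C2(C)C)c1cc(OC)ccc1OC | intermediate
3 | (S)-1-(2,5-dimethoxyphenyl)but-3-en-1-ol | C=CC[C@H](O)c1cc(OC)ccc1OC | intermediate
4 | 2-methylbut-2-ene | CC=C(C)C | starting material
5 | (S)-1-(2,5-dimethoxyphenyl)-4-methylpent-3-en-1-ol | CC(C)=CC[C@H](O)c1cc(OC)ccc1OC | intermediate
6 | tiglic acid, (E)-2-methylbut-2-enoic acid | C/C=C(\C)C(=O)O | starting material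
7 | (S)-1-(2,5-dimethoxyphenyl)-4-methylpent-3-enyl (E)-2-methylbut-2-enoate | C/C=C(\C)C(=O)O[C@@H](CC=C(C)C)c1cc(OC)ccc1OC | intermediate
8 | (S)-1-(3,6-dioxocyclohexa-1,4-dien-1-yl)-4-methylpent-3-enyl (E)-2-methylbut-2-enoate | C/C=C(\C)C(=O)O[C@@H](CC=C(C)C)C1=CC(=O)C=CC1=O | intermediate
9 | cyclohexane-1,4-dione | O=C1CCC(=O)CC1 | starting material
10 | 1,4-bis(tert-butyldimethylsilyloxy)cyclohexa-1,3-diene | CC(C)(C)[Si](C)(C)OC1=CC=C(O[Si](C)(C)C(C)(C)C)CC1 | intermediate
11 | endo Diels–Alder adduct, bridged bis(silyloxy) enedione (one facial isomer) | O=C1C([C@@H](OC(=O)/C(C)=C/C)CC=C(C)C)=CC(=O)[C@H]2[C@@H]1[C@]3(O[Si](C)(C)C(C)(C)C)CC[C@@]2(O[Si](C)(C)C(C)(C)C)C=C3 | intermediate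
12 | bridged hydroquinone, 5,8-ethano-5,8-dihydronaphthalene-1,4-diol (same bridgehead isomer) | Oc1c([C@@H](OC(=O)/C(C)=C/C)CC=C(C)C)cc(O)c2c1[C@]3(O[Si](C)(C)C(C)(C)C)CC[C@@]2(O[Si](C)(C)C(C)(C)C)C=C3 | intermediate
13 | bridged quinone, 5,8-ethano-5,8-dihydronaphthalene-1,4-dione (same bridgehead isomer) | O=C1C([C@@H](OC(=O)/C(C)=C/C)CC=C(C)C)=CC(=O)C2=C1[C@]3(O[Si](C)(C)C(C)(C)C)CC[C@@]2(O[Si](C)(C)C(C)(C)C)C=C3 | intermediate
14 | (S)-1-[5,8-bis(tert-butyldimethylsilyloxy)-1,4-dioxo-1,4-dihydronaphthalen-2-yl]-4-methylpent-3-enyl (E)-2-methylbut-2-enoate | C/C=C(\C)C(=O)O[C@@H](CC=C(C)C)C1=CC(=O)c2c(O[Si](C)(C)C(C)(C)C)ccc(O[Si](C)(C)C(C)(C)C)c2C1=O | intermediate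
15 | (S)-1-(5,8-dihydroxy-1,4-dioxo-1,4-dihydronaphthalen-2-yl)-4-methylpent-3-enyl (E)-2-methylbut-2-enoate | C/C=C(\C)C(=O)O[C@@H](CC=C(C)C)C1=CC(=O)c2c(O)ccc(O)c2C1=O | target

**Total step count:** 9
**Longest linear sequence:** 8 (steps 1 to 4 and 6 to 9)

**Steps most likely to fail**

**Step 6.**
- Two processes may outrun the cycloaddition. One is hydrogen transfer from the dihydroaromatic diene to the quinone, so that the diene aromatises and the dienophile is reduced. The other is stepwise conjugate addition with silyl migration.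
- The fallback sets out from 8 and comes back at 15. It exchanges the two-carbon bridge for an oxygen bridge.
- Succinic anhydride is bis-silylated (Me3SiCl, Et3N, ZnCl2, MeCN) to 2,5-bis(trimethylsilyloxy)furan F1, a diene that cannot aromatise by hydrogen transfer.
- Its Diels–Alder reaction with the same unsubstituted C=C of 8 (CH2Cl2, −20 to 23 °C) gives the 5,8-epoxy-bridged adduct F2.
- Dilute acid (aqueous HCl, THF, 0 °C) opens both bridgehead ketals. Tautomerisation then leads to 15 at the correct oxidation level, so steps 7 to 9 are bypassed.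

**Step 8.**
- Thermal loss of tiglic acid from the carbinol position, or radical oligomerisation of the quinone, may compete with ethylene extrusion at the temperature required.
- The fallback sets out from 5 and comes back at 15. It keeps the carboxylate leaving group out of the thermolysis.
- Alcohol 5 is silylated (TBSCl, imidazole, DMF) to the (S)-silyl ether F3 and oxidised with (NH4)2Ce(NO3)6 to the silyloxyalkyl benzoquinone F4.
- F4 is combined with diene 10 to give the endo adduct F5. This is enolised and oxidised (Et3N, Ag2O) by way of the bridged hydroquinone F6 to the bridged quinone F7, which is heated to give the tris(silyl) naphthoquinone F8.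
- A silyl ether is a far poorer leaving group than a carboxylate at every one of these stages.
- HF·pyridine in THF then gives alkannin F9.
- Only the side-chain hydroxyl of F9 is acylated by tiglic acid 6 under DCC/DMAP, because both phenols are tied up in hydrogen bonds to the quinone carbonyls. This acylation gives 15.

**Step 7.**
- Expulsion of tiglate from the transient hydroquinone through ortho-quinone methide formation, or sluggish removal of the hindered ring-fusion hydrogens, may erode the conversion.
- The fallback sets out from 11 and comes back at 13. It aromatises without ever freeing a phenol.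
- TMSOTf and Et3N (CH2Cl2, −78 to 0 °C) activate both carbonyl groups and trap the enols as the 1,4-bis(trimethylsilyloxy)arene F10.
- F10 is oxidatively desilylated with (NH4)2Ce(NO3)6 in aqueous MeCN at 0 °C, conditions the side chain has already met in step 4. This gives 13.

**Further compounds**

F1 | step 6 | 2,5-bis(trimethylsilyloxy)furan | C[Si](C)(C)Oc1ccc(O[Si](C)(C)C)o1
F2 | step 6 | 5,8-epoxy-5,8-bis(trimethylsilyloxy)-4a,5,8,8a-tetrahydronaphthalene-1,4-dione with the (S) tiglate side chain on C2 (endo, one facial isomer) | O=C1C([C@@H](OC(=O)/C(C)=C/C)CC=C(C)C)=CC(=O)[C@H]2[C@@H]1[C@]3(O[Si](C)(C)C)O[C@@]2(O[Si](C)(C)C)C=C3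
F3 | step 8 | (S)-tert-butyl[1-(2,5-dimethoxyphenyl)-4-methylpent-3-enyloxy]dimethylsilane | CC(C)=CC[C@H](O[Si](C)(C)C(C)(C)C)c1cc(OC)ccc1OC
F4 | step 8 | (S)-2-[1-(tert-butyldimethylsilyloxy)-4-methylpent-3-enyl]-1,4-benzoquinone | CC(C)=CC[C@H](O[Si](C)(C)C(C)(C)C)C1=CC(=O)C=CC1=O
F5 | step 8 | endo adduct of F4 and 10 (one facial isomer) | O=C1C([C@@H](O[Si](C)(C)C(C)(C)C)CC=C(C)C)=CC(=O)[C@H]2[C@@H]1[C@]3(O[Si](C)(C)C(C)(C)C)CC[C@@]2(O[Si](C)(C)C(C)(C)C)C=C3
F6 | step 8 | bridged hydroquinone of the silyl ether series | Oc1c([C@@H](O[Si](C)(C)C(C)(C)C)CC=C(C)C)cc(O)c2c1[C@]3(O[Si](C)(C)C(C)(C)C)CC[C@@]2(O[Si](C)(C)C(C)(C)C)C=C3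
F7 | step 8 | bridged quinone of the silyl ether series | O=C1C([C@@H](O[Si](C)(C)C(C)(C)C)CC=C(C)C)=CC(=O)C2=C1[C@]3(O[Si](C)(C)C(C)(C)C)CC[C@@]2(O[Si](C)(C)C(C)(C)C)C=C3
F8 | step 8 | (S)-5,8-bis(tert-butyldimethylsilyloxy)-2-[1-(tert-butyldimethylsilyloxy)-4-methylpent-3-enyl]-1,4-naphthoquinone | CC(C)=CC[C@H](O[Si](C)(C)C(C)(C)C)C1=CC(=O)c2c(O[Si](C)(C)C(C)(C)C)ccc(O[Si](C)(C)C(C)(C)C)c2C1=O
F9 | step 8 | alkannin, (S)-5,8-dihydroxy-2-(1-hydroxy-4-methylpent-3-enyl)-1,4-naphthoquinone | CC(C)=CC[C@H](O)C1=CC(=O)c2c(O)ccc(O)c2C1=O
F10 | step 7 | 1,4-bis(trimethylsilyloxy)-5,8-bis(tert-butyldimethylsilyloxy)-5,8-ethano-5,8-dihydronaphthalene with the (S) tiglate side chain on C2 | C[Si](C)(C)Oc1c([C@@H](OC(=O)/C(C)=C/C)CC=C(C)C)cc(O[Si](C)(C)C)c2c1[C@]3(O[Si](C)(C)C(C)(C)C)CC[C@@]2(O[Si](C)(C)C(C)(C)C)C=C3
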